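Cryptomerin B is reached in 9 steps by closing ring C of the 4‑methoxyphenyl flavone through a three‑component carbonylative annulation (step 4).

Everything rests on opening ring C of the 4‑methoxyphenyl flavone (flavone unit 1) at C4a–C4, C4–C3 and O1–C2. Because C4 is a lone carbonyl carbon flanked by C4a and C3, and O1 and C4a are ortho neighbours on ring A, an o‑iodophenol, carbon monoxide and 4‑ethynylanisole can be stitched into the pyranone in one palladium‑catalysed operation. The precursor is a diaryl ether: a 4‑aryloxy‑3,5‑dimethoxyphenol iodinated once ortho to the hydroxyl, whose aryl group carries a tert‑butyl ester whose carbonyl carbon later becomes C2 of the second flavone. Mirror symmetry of the phenol before iodination removes any regiochemical question on ring A.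

Key step: step 4

Remark: flavone unit 1 is the chromenone bearing the 4‑methoxyphenyl group and flavone unit 2 is the 5,7‑dihydroxychromenone. The target has no stereocentre, and the only stereo element in the route is the transient enaminone double bond of 10, drawn E.

Step 1
Reactants: 1 syringaldehyde; 2 tert‑butyl 4‑fluorobenzoate
Product: 3 tert‑butyl 4‑(4‑formyl‑2,6‑dimethoxyphenoxy)benzoate
Conditions: Cs2CO3, DMSO, 120 °C, N2
Reagents that add atoms: none
Why: Nucleophilic aromatic substitution (SNAr), in which the caesium phenoxide of 1 adds para to the ester of 2 and fluoride leaves from the Meisenheimer adduct, the aldehyde and the tert‑butyl ester being inert to carbonate in hot DMSO.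

Step 2
Reactants: 3 tert‑butyl 4‑(4‑formyl‑2,6‑dimethoxyphenoxy)benzoate
Product: 5 tert‑butyl 4‑(4‑hydroxy‑2,6‑dimethoxyphenoxy)benzoate, via aryl formate 4 (not isolated)
Conditions: mCPBA, CH2Cl2, 0 °C → rt; then K2CO3 (cat.), MeOH, rt
Reagents that add atoms: 3‑chloroperoxybenzoic acid (mCPBA), O=C(OO)c1cccc(Cl)c1
Why: Baeyer–Villiger (Dakin‑type) oxidation, in which the electron‑rich trioxygenated aryl group migrates in the Criegee adduct in preference to hydride to give formate 4, which mild methanolysis should cleave without touching the tert‑butyl ester.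

Step 3
Reactants: 5 tert‑butyl 4‑(4‑hydroxy‑2,6‑dimethoxyphenoxy)benzoate
Product: 6 tert‑butyl 4‑(4‑hydroxy‑3‑iodo‑2,6‑dimethoxyphenoxy)benzoate
Conditions: NIS (1.0 equiv), MeCN, −20 → 0 °C, dark
Reagents that add atoms: N‑iodosuccinimide (NIS), O=C1CCC(=O)N1I
Why: Electrophilic aromatic iodination, in which the two C–H positions ortho to the hydroxyl are the only free carbons of the activated ring and are equivalent by symmetry, so one equivalent of NIS at low temperature should give a single mono‑iodide and leave the ester‑bearing ring untouched.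

Step 4
Reactants: 6 tert‑butyl 4‑(4‑hydroxy‑3‑iodo‑2,6‑dimethoxyphenoxy)benzoate; 7 carbon monoxide; 8 4‑ethynylanisole
Product: 11 tert‑butyl 4‑{[5,7‑dimethoxy‑2‑(4‑methoxyphenyl)‑4‑oxo‑4H‑chromen‑6‑yl]oxy}benzoate, via o‑hydroxyaryl ynone 9 (not isolated), via diethylamino enaminone 10 (not isolated)
Conditions: PdCl2(dppf) (5 mol %), 8 (1.5 equiv), CO (20 bar), Et2NH, 100 °C
Reagents that add atoms: none
Why: Zerovalent palladium inserts into the C–I bond of 6, carbon monoxide insertion gives an aroylpalladium species, and amine‑assisted transfer of the acetylide of 8 followed by reductive elimination gives ynone 9 (C4a–C4 and C4–C3). Diethylamine then adds in conjugate fashion to 9 to give enaminone 10, and the neighbouring phenol oxygen attacks the amine‑bearing carbon and expels diethylamine (O1–C2). The closest known reaction type is the palladium‑catalysed carbonylative Sonogashira coupling–annulation of o‑iodophenols with terminal alkynes in a secondary amine. Ring C closes in a 6‑endo sense by addition–elimination on the enaminone, a path that has no 5‑exo counterpart leading to an aurone. No stereocentre is formed. The step needs carbonylative over direct coupling, which the CO pressure, the copper‑free system and the electron‑rich aryl group (fast CO insertion) should secure, and it needs a single acylation site, which the C–I bond placed on the symmetric phenol 5 in step 3 secures.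

Step 5
Reactants: 11 tert‑butyl 4‑{[5,7‑dimethoxy‑2‑(4‑methoxyphenyl)‑4‑oxo‑4H‑chromen‑6‑yl]oxy}benzoate
Product: 12 4‑{[5,7‑dimethoxy‑2‑(4‑methoxyphenyl)‑4‑oxo‑4H‑chromen‑6‑yl]oxy}benzoic acid
Conditions: TFA, CH2Cl2, rt
Reagents that add atoms: none
Why: Acid‑mediated tert‑butyl ester cleavage (E1 loss of isobutene), which should leave the aryl methyl ethers, the diaryl ether and the chromenone untouched.

Step 6
Reactants: 13 2,4,6‑trihydroxyacetophenone
Product: 14 1‑[2,4‑bis(benzyloxy)‑6‑hydroxyphenyl]ethan‑1‑one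
Conditions: BnBr (2.05 equiv), K2CO3, DMF, rt
Reagents that add atoms: benzyl bromide, BrCc1ccccc1
Why: Williamson etherification, in which the 4‑hydroxyl and one ortho hydroxyl are alkylated while the last ortho hydroxyl, hydrogen‑bonded to the acetyl carbonyl, is the least nucleophilic and should stay free with two equivalents of benzyl bromide.

Step 7
Reactants: 12 4‑{[5,7‑dimethoxy‑2‑(4‑methoxyphenyl)‑4‑oxo‑4H‑chromen‑6‑yl]oxy}benzoic acid; 14 1‑[2,4‑bis(benzyloxy)‑6‑hydroxyphenyl]ethan‑1‑one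
Product: 15 2‑acetyl‑3,5‑bis(benzyloxy)phenyl 4‑{[5,7‑dimethoxy‑2‑(4‑methoxyphenyl)‑4‑oxo‑4H‑chromen‑6‑yl]oxy}benzoate
Conditions: EDC·HCl, DMAP (cat.), CH2Cl2, rt
Reagents that add atoms: none
Why: Steglich esterification, in which DMAP relays the O‑acylisourea of 12 as an acylpyridinium ion that should acylate even the chelated phenol of 14, so that no separate acid chloride step is needed.

Step 8
Reactants: 15 2‑acetyl‑3,5‑bis(benzyloxy)phenyl 4‑{[5,7‑dimethoxy‑2‑(4‑methoxyphenyl)‑4‑oxo‑4H‑chromen‑6‑yl]oxy}benzoate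
Product: 17 5,7‑bis(benzyloxy)‑2‑(4‑{[5,7‑dimethoxy‑2‑(4‑methoxyphenyl)‑4‑oxo‑4H‑chromen‑6‑yl]oxy}phenyl)‑4H‑chromen‑4‑one, via 1,3‑diketone 16 (not isolated)
Conditions: LiN(SiMe3)2 (3 equiv), THF, −78 °C → rt; then AcOH, cat. H2SO4, 90 °C
Reagents that add atoms: none
Why: Baker–Venkataraman rearrangement (the lithium enolate of the acetyl group attacks the neighbouring aryl ester in an intramolecular Claisen‑type O‑to‑C acyl shift to give 16) followed by acid‑catalysed cyclodehydration, in which the freed phenol adds to the distal carbonyl and water is lost to close the second pyranone; the non‑nucleophilic amide base should spare the chromenone of flavone unit 1, and any benzyl ether lost in the acid stage converges in step 9.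

Step 9
Reactants: 17 5,7‑bis(benzyloxy)‑2‑(4‑{[5,7‑dimethoxy‑2‑(4‑methoxyphenyl)‑4‑oxo‑4H‑chromen‑6‑yl]oxy}phenyl)‑4H‑chromen‑4‑one
Product: 18 Cryptomerin B
Conditions: BCl3 (excess), C6HMe5, CH2Cl2, −78 °C → rt; then MeOH, aq. HCl
Reagents that add atoms: none
Why: Lewis acid ether cleavage, in which BCl3 removes both benzyl groups at low temperature with pentamethylbenzene trapping the benzyl cations, and should cleave only the methyl ether at C5 of flavone unit 1 because that oxygen forms a six‑membered boron chelate with the C4 carbonyl, whereas the 7‑ and 4'‑methyl ethers lack such assistance.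

Compound list
1 | syringaldehyde (4‑hydroxy‑3,5‑dimethoxybenzaldehyde) | COc1cc(C=O)cc(OC)c1O | starting material
2 | tert‑butyl 4‑fluorobenzoate | CC(C)(C)OC(=O)c1ccc(F)cc1 | starting material
3 | tert‑butyl 4‑(4‑formyl‑2,6‑dimethoxyphenoxy)benzoate | CC(C)(C)OC(=O)c1ccc(Oc2c(OC)cc(C=O)cc2OC)cc1 | intermediate
4 | tert‑butyl 4‑[4‑(formyloxy)‑2,6‑dimethoxyphenoxy]benzoate (aryl formate, not isolated) | CC(C)(C)OC(=O)c1ccc(Oc2c(OC)cc(OC=O)cc2OC)cc1 | intermediate
5 | tert‑butyl 4‑(4‑hydroxy‑2,6‑dimethoxyphenoxy)benzoate | CC(C)(C)OC(=O)c1ccc(Oc2c(OC)cc(O)cc2OC)cc1 | intermediate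
6 | tert‑butyl 4‑(4‑hydroxy‑3‑iodo‑2,6‑dimethoxyphenoxy)benzoate | CC(C)(C)OC(=O)c1ccc(Oc2c(OC)cc(O)c(I)c2OC)cc1 | intermediate
7 | carbon monoxide | [C-]#[O+] | starting material
8 | 4‑ethynylanisole | C#Cc1ccc(OC)cc1 | starting material
9 | tert‑butyl 4‑{4‑hydroxy‑2,6‑dimethoxy‑3‑[3‑(4‑methoxyphenyl)prop‑2‑ynoyl]phenoxy}benzoate (o‑hydroxyaryl ynone, not isolated) | COc1ccc(C#CC(=O)c2c(O)cc(OC)c(Oc3ccc(C(=O)OC(C)(C)C)cc3)c2OC)cc1 | intermediate
10 | tert‑butyl 4‑{3‑[(2E)‑3‑(diethylamino)‑3‑(4‑methoxyphenyl)prop‑2‑enoyl]‑4‑hydroxy‑2,6‑dimethoxyphenoxy}benzoate (enaminone, not isolated) | CCN(CC)/C(=C/C(=O)c1c(O)cc(OC)c(Oc2ccc(C(=O)OC(C)(C)C)cc2)c1OC)c1ccc(OC)cc1 | intermediate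
11 | tert‑butyl 4‑{[5,7‑dimethoxy‑2‑(4‑methoxyphenyl)‑4‑oxo‑4H‑chromen‑6‑yl]oxy}benzoate | COc1ccc(-c2cc(=O)c3c(OC)c(Oc4ccc(C(=O)OC(C)(C)C)cc4)c(OC)cc3o2)cc1 | intermediate
12 | 4‑{[5,7‑dimethoxy‑2‑(4‑methoxyphenyl)‑4‑oxo‑4H‑chromen‑6‑yl]oxy}benzoic acid | COc1ccc(-c2cc(=O)c3c(OC)c(Oc4ccc(C(=O)O)cc4)c(OC)cc3o2)cc1 | intermediate
13 | 2,4,6‑trihydroxyacetophenone | CC(=O)c1c(O)cc(O)cc1O | starting material
14 | 1‑[2,4‑bis(benzyloxy)‑6‑hydroxyphenyl]ethan‑1‑one | CC(=O)c1c(O)cc(OCc2ccccc2)cc1OCc1ccccc1 | intermediate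
15 | 2‑acetyl‑3,5‑bis(benzyloxy)phenyl 4‑{[5,7‑dimethoxy‑2‑(4‑methoxyphenyl)‑4‑oxo‑4H‑chromen‑6‑yl]oxy}benzoate | COc1ccc(-c2cc(=O)c3c(OC)c(Oc4ccc(C(=O)Oc5cc(OCc6ccccc6)cc(OCc6ccccc6)c5C(C)=O)cc4)c(OC)cc3o2)cc1 | intermediate
16 | 1‑[2,4‑bis(benzyloxy)‑6‑hydroxyphenyl]‑3‑(4‑{[5,7‑dimethoxy‑2‑(4‑methoxyphenyl)‑4‑oxo‑4H‑chromen‑6‑yl]oxy}phenyl)propane‑1,3‑dione (not isolated) | COc1ccc(-c2cc(=O)c3c(OC)c(Oc4ccc(C(=O)CC(=O)c5c(O)cc(OCc6ccccc6)cc5OCc5ccccc5)cc4)c(OC)cc3o2)cc1 | intermediate
17 | 5,7‑bis(benzyloxy)‑2‑(4‑{[5,7‑dimethoxy‑2‑(4‑methoxyphenyl)‑4‑oxo‑4H‑chromen‑6‑yl]oxy}phenyl)‑4H‑chromen‑4‑one | COc1ccc(-c2cc(=O)c3c(OC)c(Oc4ccc(-c5cc(=O)c6c(OCc7ccccc7)cc(OCc7ccccc7)cc6o5)cc4)c(OC)cc3o2)cc1 | intermediate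
18 | Cryptomerin B, 5,7‑dihydroxy‑2‑(4‑{[5‑hydroxy‑7‑methoxy‑2‑(4‑methoxyphenyl)‑4‑oxo‑4H‑chromen‑6‑yl]oxy}phenyl)‑4H‑chromen‑4‑one | COc1ccc(-c2cc(=O)c3c(O)c(Oc4ccc(-c5cc(=O)c6c(O)cc(O)cc6o5)cc4)c(OC)cc3o2)cc1 | target

Total steps: 9. Longest linear sequence: 8 steps (steps 1–5 and 7–9, from syringaldehyde 1); step 6 prepares the side fragment 14.

Steps most likely to fail

Step 4 (key step). The aryl–palladium species may couple with the alkyne before CO insertion, the aroylpalladium species may be captured by the amine, or oxidative addition may be slow at an electron‑rich phenoxide whose C–I bond is flanked on both sides. The fallback sets out from 6 and separates the events. Acetylation (Ac2O, pyridine, DMAP) should give tert‑butyl 4‑[4‑(acetyloxy)‑3‑iodo‑2,6‑dimethoxyphenoxy]benzoate F1, whose less electron‑rich ring should add to zerovalent palladium more readily. A carbonylative Sonogashira coupling of F1 with 8 in the absence of any secondary amine (PdCl2(PPh3)2, Et3N, THF, CO 1–5 bar, rt to 40 °C) should give the isolable ynone tert‑butyl 4‑{4‑(acetyloxy)‑2,6‑dimethoxy‑3‑[3‑(4‑methoxyphenyl)prop‑2‑ynoyl]phenoxy}benzoate F2. Treatment of F2 with Et2NH in EtOH at rt to 40 °C should remove the acetate and carry the ynone through enaminone 10 to the flavone, so the fallback comes back to the route at 11.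

Step 1. Substitution may be sluggish because the phenoxide of 1 is flanked by two methoxy groups and weakened by the para formyl group, while the fluoroarene is activated only by an ester; long heating may then erode the aldehyde. The fallback sets out from 2 and uses commercial 2,6‑dimethoxyphenol, the formyl‑free and more nucleophilic phenoxide. SNAr (Cs2CO3, DMSO, 110 °C) should give tert‑butyl 4‑(2,6‑dimethoxyphenoxy)benzoate F3. Iridium‑catalysed C–H borylation ([Ir(OMe)(cod)]2, 4,4'‑di‑tert‑butyl‑2,2'‑bipyridine, B2pin2, THF, 80 °C) should then functionalise the only C–H bond that has no ortho substituent, para to the diaryl ether oxygen, to give tert‑butyl 4‑[2,6‑dimethoxy‑4‑(4,4,5,5‑tetramethyl‑1,3,2‑dioxaborolan‑2‑yl)phenoxy]benzoate F4. Oxidation of the C–B bond (H2O2, aq. NaOH, THF, 0 °C) should give the phenol, so the fallback comes back to the route at 5 and replaces steps 1 and 2.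

Step 9. Ether cleavage may be incomplete or unselective: the 7‑ or 4'‑methyl ether of flavone unit 1 may be lost, benzyl cations may attack the phloroglucinol ring, or the boron chelates may be poorly soluble. The fallback sets out from 17 and splits the task. Hydrogenolysis (H2, Pd/C, THF/MeOH, rt) should remove both benzyl groups without cationic intermediates and give 5,7‑dihydroxy‑2‑(4‑{[5,7‑dimethoxy‑2‑(4‑methoxyphenyl)‑4‑oxo‑4H‑chromen‑6‑yl]oxy}phenyl)‑4H‑chromen‑4‑one F5. Chelation‑controlled mono‑demethylation of F5 with AlCl3 in MeCN at 60 °C should then cleave only the methyl ether peri to the carbonyl, so the fallback comes back to the route at 18.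

Further compounds
F1 | step 4 | tert‑butyl 4‑[4‑(acetyloxy)‑3‑iodo‑2,6‑dimethoxyphenoxy]benzoate | CC(=O)Oc1cc(OC)c(Oc2ccc(C(=O)OC(C)(C)C)cc2)c(OC)c1I
F2 | step 4 | tert‑butyl 4‑{4‑(acetyloxy)‑2,6‑dimethoxy‑3‑[3‑(4‑methoxyphenyl)prop‑2‑ynoyl]phenoxy}benzoate | COc1ccc(C#CC(=O)c2c(OC(C)=O)cc(OC)c(Oc3ccc(C(=O)OC(C)(C)C)cc3)c2OC)cc1
F3 | step 1 | tert‑butyl 4‑(2,6‑dimethoxyphenoxy)benzoate | CC(C)(C)OC(=O)c1ccc(Oc2c(OC)cccc2OC)cc1
F4 | step 1 | tert‑butyl 4‑[2,6‑dimethoxy‑4‑(4,4,5,5‑tetramethyl‑1,3,2‑dioxaborolan‑2‑yl)phenoxy]benzoate | CC(C)(C)OC(=O)c1ccc(Oc2c(OC)cc(B3OC(C)(C)C(C)(C)O3)cc2OC)cc1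
F5 | step 9 | 5,7‑dihydroxy‑2‑(4‑{[5,7‑dimethoxy‑2‑(4‑methoxyphenyl)‑4‑oxo‑4H‑chromen‑6‑yl]oxy}phenyl)‑4H‑chromen‑4‑one | COc1ccc(-c2cc(=O)c3c(OC)c(Oc4ccc(-c5cc(=O)c6c(O)cc(O)cc6o5)cc4)c(OC)cc3o2)cc1
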